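All runs are calculated for substances that don't exist; scatter was added.

The easy step is to count G, the limiting reagent of the flask asked about, charged at 0.150 M against 0.30 M of L. We assume that each E, each X and each Q holds one G, so counting them gives how much G has gone.

all flasks: L 0.30 M
- south-east: G 0.15 M; the very flask that is asked about, followed so far
- south-west: G 0.30 M; run made earlier
- flask: G 0.150 M; time 25 min

| run | time / min | E / % | X / % |
|---|---|---|---|
| south-east | 2.50 | 0.8 | 0.3 |
| south-east | 5.00 | 2.7 | 0.9 |
| south-east | 8.00 | 7.2 | 0.6 |
| south-east | 10.0 | 9.1 | 0.8 |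
| south-east | 12.0 | 10.9 | 0.9 |
| south-west | 2.00 | 1.3 | 0.1 |
| south-west | 6.00 | 8.8 | 1.6 |
| south-west | 12.0 | 21.3 | 2.8 |
| south-west | 20.0 | 33.5 | 3.1 |
| south-west | 25.0 | 38.8 | 4.5 |

(standard deviation of a reading: 0.5 percentage points)

* concentration of E at 25 min, in M
* concentration of X at 25 min, in M
* concentration of Q at 25 min, in M
* concentration of G at 25 min, in M

- percent here means L units held: one X counts as two
- the numbers in the tables scatter by 0.5 percentage points (one standard deviation)

We read the south-west run first, where the charges are equal and 1/[G] should rise linearly with time. At 25.0 min, E and X leave [G] at 0.177 M, which gives a slope of 0.0928 M⁻¹ min⁻¹.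

But E lags, so Q holds G that we do not read. The south-east line through 5.00 min and 12.0 min meets zero at a lag of 2.70 min. That lag times the final rate of E in the south-west run puts 2.86% of the L charged in Q. So [G] there is 0.168 M, and we read κ = 0.104 M⁻¹ min⁻¹, the loss constant of G: its rate of loss divided by [L][G].

Holding [L] at its charge in the flask would give 0.0688 M of G at 25 min. But [L] falls as G is used, so we integrate with both falling, and our estimate becomes 0.0766 M.

Can the south-east run test κ? Not independently: its readings at 5.00 min and 12.0 min gave the lag, and that lag set Q in the south-west run. At 12.0 min in the south-east run, κ predicts that 14.6% of the L charged has passed into G's products. E, X and the lag estimate of Q give 13.8%, but the same lag stands behind both numbers, so this shows only that our reckoning hangs together, and κ stays an estimate.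

The forecast gives 0.061 M of E, 0.0035 M of X, 0.004 M of Q and 0.078 M of G, reasoning “G ≈ 0.15 − 0.072 ≈ 0.078 M”.

The flask gives 0.0651 M of E, 0.00392 M of X, 0.00945 M of Q and 0.0652 M of G.

    L + G ⇌ Q (K = 3.70 M⁻¹, k = 0.00240 M⁻¹ s⁻¹)
    Q → E (k = 0.00340 s⁻¹)
    L + Q → X (k = 8.20 × 10⁻⁴ M⁻¹ s⁻¹)
    G ⇌ Z (K = 5.70, k = 4.30 × 10⁻⁵ s⁻¹)

At 25.0 min, Z holds 0.00633 M, a form of G that our count of E, X and Q did not include. Run backwards on the flask's [G], the integrated form gives κ = 0.134 M⁻¹ min⁻¹.

In the neighbour flask with 1.2 M of L, our κ from the readings gives 0.00855 M of G at 25 min. The computed value is 0.00588 M.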